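**Strategy.** The route rests on cutting the cyclopentane B ring (C5, C6, C8, C9, C10) into a three-carbon unit C5–C6–C8 and the two-carbon unit C9–C10. Because C6 carries the carboxyl between C5 and the quaternary C8, this unit is a latent cyclopropanecarboxylate: a thiyl-radical-catalysed (3+2) cycloaddition of vinylcyclopropane 13, bearing two identical propargyl arms on C8 (future C14/C13/C12 and C15/C16/C17), with menthyloxybutenolide 14 (C20, C10, C9, C11) forms C8–C9 and C5–C10 at once and delivers ring B with every substituent in place. Ring A and the 19,20-lactone, then rings C and D, are annulated onto this core.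

Key step: step 9

Remarks on the chemistry:
- Gibberellane numbering (C1–C20) is used for all intermediates; β is the face of H-5, H-9, C-7 and 2-OH, α the face of C-19, C-20 and C-11.
- The target is the 2β,13-dihydroxy C20 gibberellin with the 19,20-lactone, the free C7 acid and the 16-methylene group.
- Compounds 2, 10, 14 and 16 are assumed to be purchased.
- 11–13 are carried as mixtures of C5 epimers, since C5 is flattened in step 9.

**Step 1**
Reactants: 1 diethyl malonate; 2 3-bromo-1-(trimethylsilyl)prop-1-yne (2.1 equiv)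
Product: 3 diethyl 2,2-bis[3-(trimethylsilyl)prop-2-ynyl]malonate
Conditions: NaH (2.2 equiv), THF/DMF, 0 °C to rt
Reagents that add atoms: none
Why: Double SN2 C-alkylation of the malonate enolate installs both identical arms on the future C8; no stereocentre is formed.

**Step 2**
Reactants: 3
Product: 4 ethyl 5-(trimethylsilyl)-2-[3-(trimethylsilyl)prop-2-ynyl]pent-4-ynoate
Conditions: LiCl, H2O (2 equiv), DMSO, 140 °C
Reagents that add atoms: none
Why: Krapcho dealkoxycarbonylation removes one ester under neutral conditions that should leave the alkynylsilanes intact.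

**Step 3**
Reactants: 4
Product: 5 5-(trimethylsilyl)-2-[3-(trimethylsilyl)prop-2-ynyl]pent-4-ynal
Conditions: DIBAL-H (1.05 equiv), CH2Cl2, −78 °C
Reagents that add atoms: none
Why: Partial ester reduction through the stable tetrahedral aluminate should stop at the aldehyde (future C5).

**Step 4**
Reactants: 5; 6 methyl acrylate
Product: 7 Morita–Baylis–Hillman alcohol (racemic)
Conditions: DABCO (1 equiv), MeOH (cat.), neat 6, rt, several days
Reagents that add atoms: none
Why: The Morita–Baylis–Hillman reaction joins C5 to C4 of the acrylate (C4, C18, C19); the carbinol centre is racemic and is destroyed in the next step.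

**Step 5**
Reactants: 7
Product: 9 2-(methoxycarbonyl)-1,3-diene, via allylic mesylate 8 (not isolated)
Conditions: MsCl, Et3N, CH2Cl2, 0 °C; then DBU, 40 °C
Reagents that add atoms: none
Why: Sulfonylation and base-induced elimination can only remove the single β-hydrogen at C8, giving the C8=C5–C4(=C18) diene, whose fully substituted terminus should suppress Diels–Alder dimerisation.

**Step 6**
Reactants: 9; 10 tert-butyl diazoacetate (slow addition)
Product: 11 vinylcyclopropane diester (C6 S; cis/trans mixture at C5)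
Conditions: CuOTf (2 mol %), (R,R)-t-Bu-bis(oxazoline) (2.2 mol %), CH2Cl2, rt
Reagents that add atoms: none
Why: Copper–bis(oxazoline) asymmetric cyclopropanation of the chrysanthemate type; the electrophilic carbenoid should choose the trisubstituted C8=C5 bond over the acrylate and the silylalkynes, and the ligand antipode is chosen to set C6 as S (the only cyclopropane centre that survives).

**Step 7**
Reactants: 11
Product: 12 allylic alcohol (C19–OH)
Conditions: DIBAL-H (2.2 equiv), CH2Cl2, −78 °C
Reagents that add atoms: none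
Why: DIBAL-H 1,2-reduction of the methyl enoate to the allylic alcohol should spare the hindered tert-butyl cyclopropanecarboxylate at −78 °C.

**Step 8**
Reactants: 12
Product: 13 triethylsilyl ether (cycloaddition precursor)
Conditions: TESCl, imidazole, CH2Cl2, 0 °C
Reagents that add atoms: chlorotriethylsilane, CC[Si](Cl)(CC)CC
Why: Standard silylation of the primary allylic alcohol, giving an electron-rich 1,1-disubstituted vinyl group as the radical trigger.

**Step 9**
Reactants: 13 triethylsilyl ether (cycloaddition precursor); 14 (R)-γ-(l-menthyloxy)-α,β-butenolide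
Product: 15 (3+2) cycloadduct (ring B fused cis to the C20/C11 lactone acetal)
Conditions: PhSSPh (20 mol %), AIBN (10 mol %), PhH, 80 °C, sunlamp; the butenolide is used in excess and the surplus recovered
Reagents that add atoms: none
Why: PhS• adds to the terminal methylene C18, the cyclopropylcarbinyl radical at C4 opens by C5–C8 scission to the nucleophilic tertiary C8 radical, which adds to the β-carbon C9 of 14 (bond C8–C9); the α-lactonyl radical at C10 closes 5-exo-trig onto C5 of the transient allyl sulfide (bond C5–C10, ring B), and β-scission returns PhS• and the C4=C18 methylene. The closest known reaction type is the thiyl-radical-catalysed vinylcyclopropane–alkene (3+2) cycloaddition with electron-poor alkenes. C9 is set by attack anti to the C11 menthyloxy group, as is usual for radical additions to γ-alkoxybutenolides, and C10 by the 5-exo closure on a five-membered lactone, which can only give the cis-fused bicycle. C5 is set by A(1,3) strain in the trisubstituted allyl sulfide, which holds H-6 in the alkene plane so that C10 attacks anti to the C6 ester and C4 ends α, cis to C20; C6 is the ligand-set centre and is not touched. The step needs opening towards C8 rather than the ester-stabilised C6 radical, which should follow because opening is reversible and only the tertiary alkyl radical is polarity-matched to the butenolide, and it needs the 5-exo-trig closure onto the electron-rich alkene to outrun 5-exo-dig attack on the silylalkyne arms. C8 carries two identical arms and is not yet stereogenic.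

**Step 10**
Reactants: 16 (S)-glycidol
Product: 17 (R)-glycidyl triflate (used directly)
Conditions: Tf2O, 2,6-lutidine, CH2Cl2, −78 °C
Reagents that add atoms: triflic anhydride, O=S(=O)(OS(=O)(=O)C(F)(F)F)C(F)(F)F
Why: O-sulfonylation of the primary alcohol leaves the epoxide and its stereocentre (future C2) untouched; the descriptor changes only through the priority rules.

**Step 11**
Reactants: 15; 17
Product: 18 C10-glycidyl lactone (C1 on the β face)
Conditions: LiHMDS (1.1 equiv), THF/HMPA, −78 °C; then 17, −78 to −40 °C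
Reagents that add atoms: none
Why: Alkylation of the cis-fused bicyclic lactone enolate at the ring-fusion carbon takes place on the convex β face and by triflate displacement rather than epoxide opening, making C10 quaternary with C1 β and C20 α.

**Step 12**
Reactants: 18
Product: 19 iodohydrin (C3–I, C2–OH)
Conditions: LiI, AcOH (2 equiv), THF, 0 °C to rt
Reagents that add atoms: lithium iodide, [Li+].[I-]
Why: Buffered epoxide opening by iodide at the terminal carbon C3 leaves the C2–O bond and configuration unchanged.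

**Step 13**
Reactants: 19
Product: 20 C2 tert-butyldimethylsilyl ether
Conditions: TBSOTf, 2,6-lutidine, CH2Cl2, −78 °C
Reagents that add atoms: tert-butyldimethylsilyl triflate, CC(C)(C)[Si](C)(C)OS(=O)(=O)C(F)(F)F
Why: Silylation blocks epoxide re-formation from the iodohydrin under the basic conditions that follow.

**Step 14**
Reactants: 20
Product: 23 triol iodide, via lactol 21 (not isolated), via TES diol 22 (not isolated)
Conditions: DIBAL-H (1.2 equiv), CH2Cl2, −78 °C; NaBH4, MeOH, 0 °C; PPTS, MeOH, rt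
Reagents that add atoms: none
Why: DIBAL-H reduces the lactone to the lactol without touching the tert-butyl ester; the bis-acetal then opens and borohydride reduces both aldehydes (C20 and C11) with loss of menthol, and PPTS removes only the primary allylic TES group.

**Step 15**
Reactants: 23
Product: 25 α-methylene δ-lactone (19,20-olide), via hydroxy lactol 24 (not isolated)
Conditions: MnO2 (excess), CH2Cl2, rt
Reagents that add atoms: none
Why: MnO2 oxidises only the allylic C19 alcohol; the enal is captured by the cis C20 hydroxyl as a six-membered lactol that is oxidised further (tandem oxidative lactonisation), while C11–OH is not allylic and stays.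

**Step 16**
Reactants: 25
Product: 27 ring-A-closed lactone alcohol, via lactone enolate 26 (not isolated)
Conditions: L-Selectride (2.2 equiv), THF, −78 °C; then HMPA, −78 to 0 °C
Reagents that add atoms: none
Why: Reductive alkylation: conjugate hydride addition to C18 gives the lactone enolate, which is alkylated by the C3 iodide (6-exo-tet); the tether from C10 can only reach one face, so the bridged bicyclo[3.3.1] skeleton fixes C4 with C19 α and the new methyl β.

**Step 17**
Reactants: 27
Product: 28 bis(terminal alkyne)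
Conditions: K2CO3, MeOH, rt
Reagents that add atoms: none
Why: Methanolysis of the alkynyl–silicon bonds; the bridged lactone, tert-butyl ester and TBS ether should survive.

**Step 18**
Reactants: 28
Product: 30 hydroxy methyl ketone, via cyclic enol ether 29 (not isolated)
Conditions: JohnPhosAu(MeCN)SbF6 (5 mol %), CH2Cl2, rt; then PPTS, THF/H2O
Reagents that add atoms: water, O
Why: Gold(I)-catalysed 6-exo-dig hydroalkoxylation by C11–OH reaches only the propargyl arm on the same (α) face of ring B (cis-fused oxacycle), and hydrolysis of the enol ether gives a directed Markovnikov hydration that differentiates the two arms and makes C8 stereogenic.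

**Step 19**
Reactants: 30
Product: 31 iodo ketone (C11–I)
Conditions: PPh3, I2, imidazole, CH2Cl2, 0 °C
Reagents that add atoms: iodine, II
Why: Appel reaction on the primary alcohol of the open hydroxy-ketone form.

**Step 20**
Reactants: 31
Product: 32 ring-C ketone (13-oxo, propargyl on C8)
Conditions: LiHMDS (1.1 equiv), THF/HMPA, −78 to 0 °C
Reagents that add atoms: none
Why: Kinetic enolisation at the methyl group (C12) and 6-exo-tet C-alkylation by C11–I close ring C cis-fused to ring B.

**Step 21**
Reactants: 32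
Product: 33 hydroxy acid (free 2β-OH and C7 acid)
Conditions: TFA/CH2Cl2 (1:1), 0 °C to rt; then THF/H2O
Reagents that add atoms: none
Why: Acidolysis removes the tert-butyl ester and the TBS ether before the acid-sensitive 13-hydroxy-16-ene unit exists.

**Step 22**
Reactants: 33
Product: 34 target gibberellin (2β,13-dihydroxy 19,20-lactone 7-acid with 16-methylene)
Conditions: SmI2 (3 equiv), HMPA, t-BuOH, THF, 0 °C to rt
Reagents that add atoms: none
Why: Samarium ketyl–alkyne reductive cyclisation (5-exo-dig) joins C13 to C16, giving the bridgehead 13-hydroxyl and the 16-methylene; the C13 configuration is dictated by the bicyclo[3.2.1] bridge.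

**Compound list**

1 | diethyl malonate | CCOC(=O)CC(=O)OCC | starting material
2 | 3-bromo-1-(trimethylsilyl)prop-1-yne | C[Si](C)(C)C#CCBr | starting material
3 | diethyl 2,2-bis[3-(trimethylsilyl)prop-2-yn-1-yl]malonate | CCOC(=O)C(CC#C[Si](C)(C)C)(CC#C[Si](C)(C)C)C(=O)OCC | intermediate
4 | ethyl 5-(trimethylsilyl)-2-[3-(trimethylsilyl)prop-2-yn-1-yl]pent-4-ynoate | CCOC(=O)C(CC#C[Si](C)(C)C)CC#C[Si](C)(C)C | intermediate
5 | 5-(trimethylsilyl)-2-[3-(trimethylsilyl)prop-2-yn-1-yl]pent-4-ynal (C8 with both arms; CHO = C5) | O=CC(CC#C[Si](C)(C)C)CC#C[Si](C)(C)C | intermediate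
6 | methyl acrylate (C4, C18, C19) | C=CC(=O)OC | starting material
7 | methyl 3-hydroxy-2-methylidene-7-(trimethylsilyl)-4-[3-(trimethylsilyl)prop-2-yn-1-yl]hept-6-ynoate, racemic | C=C(C(=O)OC)C(O)C(CC#C[Si](C)(C)C)CC#C[Si](C)(C)C | intermediate
8 | 3-O-methanesulfonate of 7 | C=C(C(=O)OC)C(OS(C)(=O)=O)C(CC#C[Si](C)(C)C)CC#C[Si](C)(C)C | intermediate (not isolated)
9 | methyl 2-methylidene-7-(trimethylsilyl)-4-[3-(trimethylsilyl)prop-2-yn-1-yl]hept-3-en-6-ynoate | C=C(C(=O)OC)C=C(CC#C[Si](C)(C)C)CC#C[Si](C)(C)C | intermediate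
10 | tert-butyl diazoacetate (C6, C7) | [N-]=[N+]=CC(=O)OC(C)(C)C | starting material
11 | tert-butyl (1S)-3-(3-methoxy-3-oxoprop-1-en-2-yl)-2,2-bis[3-(trimethylsilyl)prop-2-yn-1-yl]cyclopropane-1-carboxylate; cyclopropane = C6 (C1, S), C8 (C2), C5 (C3, both epimers) | C[Si](C)(C)C#CCC1(CC#C[Si](C)(C)C)C(C(=C)C(=O)OC)[C@@H]1C(=O)OC(C)(C)C | intermediate
12 | tert-butyl (1S)-3-(3-hydroxyprop-1-en-2-yl)-2,2-bis[3-(trimethylsilyl)prop-2-yn-1-yl]cyclopropane-1-carboxylate | C[Si](C)(C)C#CCC1(CC#C[Si](C)(C)C)C(C(=C)CO)[C@@H]1C(=O)OC(C)(C)C | intermediate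
13 | triethylsilyl ether of 12 | C[Si](C)(C)C#CCC1(CC#C[Si](C)(C)C)C(C(=C)CO[Si](CC)(CC)CC)[C@@H]1C(=O)OC(C)(C)C | intermediate
14 | (5R)-5-{[(1R,2S,5R)-5-methyl-2-(propan-2-yl)cyclohexyl]oxy}furan-2(5H)-one | O=C1C=C[C@H](O[C@@H]2C[C@H](C)CC[C@H]2C(C)C)O1 | starting material
15 | cycloadduct: cyclopentane ring B (C5, C6, C8, C9, C10) cis-fused at C9–C10 to the γ-lactone C20(=O)–O–C11(OMenthyl); H-5, H-9, H-10 and CO2tBu β; C4 vinyl unit α; OMenthyl trans to C8 | C[Si](C)(C)C#CCC1(CC#C[Si](C)(C)C)[C@H]2[C@H](O[C@@H]3C[C@H](C)CC[C@H]3C(C)C)OC(=O)[C@H]2[C@@H](C(=C)CO[Si](CC)(CC)CC)[C@@H]1C(=O)OC(C)(C)C | intermediate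
16 | (S)-glycidol | OC[C@H]1CO1 | starting material
17 | [(2R)-oxiran-2-yl]methyl trifluoromethanesulfonate | FC(F)(F)S(=O)(=O)OC[C@H]1CO1 | intermediate
18 | 15 alkylated at C10 with the oxiranylmethyl group (C1 β; C2, C3 as epoxide) | C[Si](C)(C)C#CCC1(CC#C[Si](C)(C)C)[C@H]2[C@H](O[C@@H]3C[C@H](C)CC[C@H]3C(C)C)OC(=O)[C@@]2(C[C@H]3CO3)[C@@H](C(=C)CO[Si](CC)(CC)CC)[C@@H]1C(=O)OC(C)(C)C | intermediate
19 | iodohydrin of 18 (C2–OH, C3–I) | C[Si](C)(C)C#CCC1(CC#C[Si](C)(C)C)[C@H]2[C@H](O[C@@H]3C[C@H](C)CC[C@H]3C(C)C)OC(=O)[C@@]2(C[C@H](O)CI)[C@@H](C(=C)CO[Si](CC)(CC)CC)[C@@H]1C(=O)OC(C)(C)C | intermediate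
20 | C2 TBS ether of 19 | C[Si](C)(C)C#CCC1(CC#C[Si](C)(C)C)[C@H]2[C@H](O[C@@H]3C[C@H](C)CC[C@H]3C(C)C)OC(=O)[C@@]2(C[C@H](O[Si](C)(C)C(C)(C)C)CI)[C@@H](C(=C)CO[Si](CC)(CC)CC)[C@@H]1C(=O)OC(C)(C)C | intermediate
21 | lactol of 20 (C20 hemiacetal, anomers) | C[Si](C)(C)C#CCC1(CC#C[Si](C)(C)C)[C@H]2[C@H](O[C@@H]3C[C@H](C)CC[C@H]3C(C)C)OC(O)[C@@]2(C[C@H](O[Si](C)(C)C(C)(C)C)CI)[C@@H](C(=C)CO[Si](CC)(CC)CC)[C@@H]1C(=O)OC(C)(C)C | intermediate (not isolated)
22 | C20/C11 diol still carrying the C19 TES ether | C[Si](C)(C)C#CCC1(CC#C[Si](C)(C)C)[C@@H](CO)[C@](CO)(C[C@H](O[Si](C)(C)C(C)(C)C)CI)[C@@H](C(=C)CO[Si](CC)(CC)CC)[C@@H]1C(=O)OC(C)(C)C | intermediate (not isolated)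
23 | triol (C19–OH allylic, C20–OH, C11–OH) with C2–OTBS and C3–I | C[Si](C)(C)C#CCC1(CC#C[Si](C)(C)C)[C@@H](CO)[C@](CO)(C[C@H](O[Si](C)(C)C(C)(C)C)CI)[C@@H](C(=C)CO)[C@@H]1C(=O)OC(C)(C)C | intermediate
24 | six-membered lactol from the C19 enal and C20–OH | C[Si](C)(C)C#CCC1(CC#C[Si](C)(C)C)[C@@H](CO)[C@@]2(C[C@H](O[Si](C)(C)C(C)(C)C)CI)COC(O)C(=C)[C@H]2[C@@H]1C(=O)OC(C)(C)C | intermediate (not isolated)
25 | α-methylene δ-lactone C19(=O)–O–C20 cis-fused to ring B, C11–OH free | C[Si](C)(C)C#CCC1(CC#C[Si](C)(C)C)[C@@H](CO)[C@@]2(C[C@H](O[Si](C)(C)C(C)(C)C)CI)COC(=O)C(=C)[C@H]2[C@@H]1C(=O)OC(C)(C)C | intermediate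
26 | dilithium lactone enolate / C11 alkoxide | [Li+].[Li+].C[Si](C)(C)C#CCC1(CC#C[Si](C)(C)C)[C@@H](C[O-])[C@@]2(C[C@H](O[Si](C)(C)C(C)(C)C)CI)COC([O-])=C(C)[C@H]2[C@@H]1C(=O)OC(C)(C)C | intermediate (not isolated)
27 | rings A and B with the 19,20-lactone in place (C4 quaternary, 2β-OTBS), C11–OH, two silylpropargyl arms on C8 | C[Si](C)(C)C#CCC1(CC#C[Si](C)(C)C)[C@@H](CO)[C@]23COC(=O)[C@](C)(C[C@@H](O[Si](C)(C)C(C)(C)C)C2)[C@H]3[C@@H]1C(=O)OC(C)(C)C | intermediate
28 | 27 with both alkynes terminal | C#CCC1(CC#C)[C@@H](CO)[C@]23COC(=O)[C@](C)(C[C@@H](O[Si](C)(C)C(C)(C)C)C2)[C@H]3[C@@H]1C(=O)OC(C)(C)C | intermediate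
29 | cyclic enol ether O(C11)–C13(=C12H2) on the α arm | C=C1C[C@@]2(CC#C)[C@@H](CO1)[C@]34COC(=O)[C@](C)(C[C@@H](O[Si](C)(C)C(C)(C)C)C3)[C@H]4[C@@H]2C(=O)OC(C)(C)C | intermediate (not isolated)
30 | hydroxy methyl ketone: α arm = C14H2–C13(=O)–C12H3, β arm = propargyl (C15–C17) | CC(=O)C[C@@]1(CC#C)[C@@H](CO)[C@]23COC(=O)[C@](C)(C[C@@H](O[Si](C)(C)C(C)(C)C)C2)[C@H]3[C@@H]1C(=O)OC(C)(C)C | intermediate
31 | C11 iodide of 30 | CC(=O)C[C@@]1(CC#C)[C@@H](CI)[C@]23COC(=O)[C@](C)(C[C@@H](O[Si](C)(C)C(C)(C)C)C2)[C@H]3[C@@H]1C(=O)OC(C)(C)C | intermediate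
32 | tetracyclic 13-ketone (rings A, B, C and lactone) with propargyl on C8, tert-butyl ester and 2β-OTBS | C#CC[C@]12CC(=O)CC[C@H]1[C@]34COC(=O)[C@](C)(C[C@@H](O[Si](C)(C)C(C)(C)C)C3)[C@H]4[C@@H]2C(=O)OC(C)(C)C | intermediate
33 | 32 with free 2β-OH and free C7 acid | C#CC[C@]12CC(=O)CC[C@H]1[C@]34COC(=O)[C@](C)(C[C@@H](O)C3)[C@H]4[C@@H]2C(=O)O | intermediate
34 | target gibberellin: 2β,13-dihydroxy C20 gibberellin 19,20-lactone with the free C7 acid and the 16-methylene group | C=C1C[C@]23C[C@@]1(O)CC[C@H]2[C@]12COC(=O)[C@](C)(C[C@@H](O)C1)[C@H]2[C@@H]3C(=O)O | target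

**Step count.** 22 steps in total; longest linear sequence 21 steps (steps 1–9 and 11–22; step 10 is a side branch).

**Steps most likely to fail**

Step 9. Chain propagation may stall because the cyclopropylcarbinyl radical re-closes, or opens towards the ester-stabilised C6 radical, faster than the tertiary C8 radical is trapped intermolecularly. The 5-exo closure may also show poor facial selectivity at C5. The fallback sets out from 13 and comes back at 15; it separates ring opening from annulation. 13 is irradiated with diphenyl diselenide (visible light, CH2Cl2) to give the ring-opened 1,5-bis(phenylselanyl) adduct F1, a stable tertiary selenide that already holds the allyl selenide acceptor. F1 and an excess of 14 are then treated with hexabutylditin under irradiation (PhH, 80 °C). Selenium abstraction gives the same C8 radical irreversibly; conjugate addition to 14, 5-exo closure and loss of PhSe• should give 15 (group-transfer radical annulation with a fragmenting allyl selenide).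

Step 16. Hydride may attack the primary iodide, or the enolate may be protonated before the slow bridging alkylation. The fallback sets out from 25 and comes back at 27; it replaces enolate alkylation by a reductive aldol ring closure. 25 is silylated at C11–OH (TESCl, imidazole) to the TES ether F2. The iodide is oxidised (AgBF4, DMSO; then Et3N; Kornblum oxidation) to the C3 aldehyde F3. Copper hydride ([(Ph3P)CuH]6, toluene, −40 °C to rt) effects conjugate reduction and intramolecular aldol addition to the 3-hydroxy lactone F4, with ring A closed and the same forced C4 configuration. The C3 alcohol is converted with thiocarbonyldiimidazole into the thiocarbamate F5 and removed with Bu3SnH/AIBN (Barton–McCombie deoxygenation) to give the TES ether F6. PPTS in MeOH then returns 27.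

Step 18. The gold catalyst may engage the 1,6-diyne or the enol ether/alkyne pair in cycloisomerisation instead of the directed hydration, or the wrong arm may be hydrated. The fallback sets out from 28 and comes back at 32, bypassing 30 and 31. C11–OH is oxidised with Dess–Martin periodinane to the aldehyde F7. Acid-catalysed intramolecular alkyne–carbonyl metathesis (TfOH cat., CH2Cl2), in which the terminal carbon C12 of the syn arm attacks the aldehyde, gives the cyclohexenone F8 (C11=C12–C13=O). Conjugate reduction with [(Ph3P)CuH]6 then gives 32.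

**Further compounds**

F1 | step 9 | tert-butyl ester of the ring-opened 1,5-bis(phenylselanyl) adduct of 13 (C8–SePh, C18–SePh, C5=C4 alkene) | C[Si](C)(C)C#CCC(CC#C[Si](C)(C)C)([Se]c1ccccc1)[C@H](C=C(C[Se]c1ccccc1)CO[Si](CC)(CC)CC)C(=O)OC(C)(C)C
F2 | step 16 | C11 triethylsilyl ether of 25 | C[Si](C)(C)C#CCC1(CC#C[Si](C)(C)C)[C@@H](CO[Si](CC)(CC)CC)[C@@]2(C[C@H](O[Si](C)(C)C(C)(C)C)CI)COC(=O)C(=C)[C@H]2[C@@H]1C(=O)OC(C)(C)C
F3 | step 16 | C3 aldehyde from F2 | C[Si](C)(C)C#CCC1(CC#C[Si](C)(C)C)[C@@H](CO[Si](CC)(CC)CC)[C@@]2(C[C@H](O[Si](C)(C)C(C)(C)C)C=O)COC(=O)C(=C)[C@H]2[C@@H]1C(=O)OC(C)(C)C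
F4 | step 16 | 3-hydroxy ring-A lactone (reductive aldol product) | C[Si](C)(C)C#CCC1(CC#C[Si](C)(C)C)[C@@H](CO[Si](CC)(CC)CC)[C@]23COC(=O)[C@](C)(C(O)[C@@H](O[Si](C)(C)C(C)(C)C)C2)[C@H]3[C@@H]1C(=O)OC(C)(C)C
F5 | step 16 | 3-O-(imidazol-1-ylcarbonothioyl) derivative of F4 | C[Si](C)(C)C#CCC1(CC#C[Si](C)(C)C)[C@@H](CO[Si](CC)(CC)CC)[C@]23COC(=O)[C@](C)(C(OC(=S)n4ccnc4)[C@@H](O[Si](C)(C)C(C)(C)C)C2)[C@H]3[C@@H]1C(=O)OC(C)(C)C
F6 | step 16 | C11 triethylsilyl ether of 27 | C[Si](C)(C)C#CCC1(CC#C[Si](C)(C)C)[C@@H](CO[Si](CC)(CC)CC)[C@]23COC(=O)[C@](C)(C[C@@H](O[Si](C)(C)C(C)(C)C)C2)[C@H]3[C@@H]1C(=O)OC(C)(C)C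
F7 | step 18 | C11 aldehyde from 28 | C#CCC1(CC#C)[C@@H](C=O)[C@]23COC(=O)[C@](C)(C[C@@H](O[Si](C)(C)C(C)(C)C)C2)[C@H]3[C@@H]1C(=O)OC(C)(C)C
F8 | step 18 | ring-C cyclohexenone (C11=C12–C13=O) | C#CC[C@]12CC(=O)C=C[C@H]1[C@]34COC(=O)[C@](C)(C[C@@H](O[Si](C)(C)C(C)(C)C)C3)[C@H]4[C@@H]2C(=O)OC(C)(C)C
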